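Each vessel below gets 2.5 min, on average in the tank, and I start from which step is done by when.

| setting | larch | elm | birch | oak |
|---|---|---|---|---|
| substrate | 0.32 M | 0.32 M | 0.32 M | 0.32 M |
| coupling partner | 0.480 M | 0.480 M (fed, over 2.00 min) | 0.480 M | 0.480 M |
| free catalyst | 0.16 mM | 0.16 mM | 0.16 mM | 0.16 mM |
| impurity | 0.14 mM | 0.14 mM | 0.14 mM | 0.14 mM |
| time | 2.5 min | 2.5 min |  | 2.5 min |
| remark | a tube with plug flow, the mixed feed as stated, residence time 2.5 min | a stirred flask in which coupling partner is dosed at a steady rate over 2.00 min without added volume, worked up at 2.5 min | a single well-mixed tank run continuously and read at steady state, 2.5 min in it on average | a closed flask charged with all of it at once and left for 2.5 min |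

    substrate + free catalyst → free catalyst + intermediate (k1 = 441 L mol⁻¹ s⁻¹)
    coupling partner + free catalyst + intermediate → free catalyst + product (k2 = 935 L² mol⁻² s⁻¹)
    free catalyst + impurity → spent catalyst (k3 = 1.53 × 10⁵ L mol⁻¹ s⁻¹)

1. the set-up with the highest amount of intermediate at the outlet or at the end, in percent of the substrate put in ("none" if the first two lie within 2 percentage points) (larch / elm / birch / oak / none)
2. amount of intermediate at the outlet or at the end, in percent of the substrate put in, larch
3. amount of intermediate at the outlet or at the end, in percent of the substrate put in, elm
4. amount of intermediate at the outlet or at the end, in percent of the substrate put in, birch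
5. amount of intermediate at the outlet or at the end, in percent of the substrate put in, oak

- the stated concentrations are those of everything mixed, before any reaction; amounts are the same in each set-up
- the feed brings no volume worth counting
- run time (larch): 2.5 min

The top rung of my ladder is step 3. Impurity takes catalyst one for one, and 0.14 mM stands against 0.16 mM. The live catalyst, 0.0200 mM, is charged catalyst minus charged impurity. Even at that level the time of impurity against catalyst is about 0.327 s, far shorter than the run. Steps 1 and 2 hand it back, so step 1 is pseudo-first-order in substrate with a time of 1.89 min. Step 2, at the charged [coupling partner], has nearly the same time, 1.86 min. The run is 1.32 times the first of these, so at its end I expect intermediate still to be made while it is used up.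

For oak, and for larch, which runs the same course along its length, I expect 26.6% substrate left. Treating the two times as equal gives 35.2% intermediate. But [coupling partner] falls, so I replace its curve by its mean, 0.419 M. The second time becomes 2.13 min and intermediate 38.0%, so the mean is worth 2.8 percentage points. For elm and birch I stop here.

The forecast names elm, with 36% for larch, 43% for elm, 27% for birch and 36% for oak: “Dosing the coupling partner starves the consuming step early and so holds up the most intermediate”. My oak figure stands above its one.

The simulation gives elm the most, 43.7%, against 38.3% in larch, 38.3% in oak and 27.4% in birch. Oak is not at rest at 2.5 min: it still holds 26.5% substrate. At ten times the time, 25.0 min, oak has 0.646% intermediate and 99.4% product, with 33.8% of its coupling partner left, while free catalyst still reads 12.5%, and my live catalyst of 0.0200 mM is 12.5% of the charge. Elm then holds 0.661% intermediate.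

A tube like larch with 8.4 × 10⁻⁵ M impurity should have 0.0760 mM live catalyst, 47.5% of the charge, which should leave 0.656% substrate. It reads 47.5% free catalyst, 0.654% substrate, 11.9% intermediate and 87.4% product.

(All constants were set for the occasion; the rest is arithmetic.)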